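**Conventions.** Ring atoms of the target carry the numbering of [1]benzofuro[3,2-a]oxanthrene.
- Ring A = C1, C2, C3, C4, C4a, C13a.
- Ring B = C5a, C6, C7, C7a, C12b, C12c.
- Ring C = C8a, C9, C10, C11, C12, C12a.
- O5 (C4a–O–C5a) and O13 (C12c–O–C13a) are the dioxin oxygens; O8 (C7a–O–C8a) is the furan oxygen.
- Ring D is the aryloxy ring on C4, ring E the aryloxy ring on C9.

**Assumption.** Di-tert-butoxyethyne 15 is taken as a purchasable reagent; it is a known, distillable alkyne that loses isobutene on warming and is therefore stored and used cold.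

## Analysis of the target

Phlorofucofuroeckol A (29, C30H18O14) is a pentacyclic [1]benzofuro[3,2-a]oxanthrene. Ring A is fused through the 1,4-dioxin oxygens O5 and O13 to ring B, ring B is fused through the furan (O8 and the C12a–C12b bond) to ring C, and 3,5-dihydroxyphenoxy rings D and E sit on C4 and C9. There is no stereocentre, so the problem is purely regiochemical: fourteen oxygens, nine of them free hydroxyls, must be placed on five benzene rings that all derive from the same 1,3,5-trioxygenated unit. Ring B is the hardest part. C12c, C5a and C6 carry three adjacent oxygens with three different fates (O13, O5, free OH), C7 carries hydrogen, and C7a and C12b are the 2- and 3-carbons of the furan, so five of six carbons are substituted and no two substituents are equivalent. The dioxin must also be fused in one of two possible orientations, because ring A is unsymmetrical (aryloxy on C4 beside C4a, hydroxyl on C1 beside C13a). All rings are very electron-rich: SNAr needs a temporary activating group, electrophilic substitution cannot tell C2, C7, C11 and the six CH positions of rings D and E apart, and the free nonaphenol is oxidised by air and can exchange ethers in strong acid. The feature that decides the strategy is the sequence C12c(O)–C5a(O)–C6(O)–C7(H) laid on the C7a=C12b bond of a benzofuran. This is exactly the pattern that a vinylketene–alkyne benzannulation writes onto a heteroaryl diazomethyl ketone when the alkyne is a 1,2-dialkoxyalkyne, and the ketene oxygen then arrives as the only free hydroxyl. Sensitive functions on the way are the diazo ketone 14 (light, acid), the aryl tert-butyl ethers (acid) and the aldehydes (base, oxidants).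

## Retrosynthetic reasoning

**29 from 28.** Only the seven O–CH3 bonds are cut. Methyl ethers are chosen because the purchased building blocks 1, 3 and 21 already carry them and because they survive light, base, peracid and copper catalysis. The forward step is one global Lewis-acid demethylation, placed last so that the air-sensitive nonaphenol is never carried through another reaction.

**28 from 27.** The dioxin is opened at C4a–O5. This bond, and not O13–C13a, is made last because its closure is intramolecular and can only give a six-membered ring: the oxygen on C5a reaches C4a, the oxygen on C6 does not. The forward step is a copper-catalysed intramolecular aryl ether formation from the bromide on C4a, so ring A needs no activation at that carbon.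

**27 from 26, and 26 from 24.** These are two changes of functional groups. The hydroxyls on C5a and C6 go back to tert-butyl ethers, and the C1 hydroxyl of ring A goes back to a formyl group (Dakin oxidation). The formyl group is the device for ring A: it is a masked hydroxyl and, before it is oxidised, the only electron-withdrawing group an SNAr on this pentaoxygenated ring can use.

**24 from 20 and 23.** The diaryl ether bond O13–C13a is cut. In 23 the fluoride on C13a is ortho to the formyl group; in 20 the hydroxyl on C12c is the only free one. The orientation of the future dioxin with respect to ring A is therefore fixed by the constitution of the two partners and not by selective protection. 23 goes back to 22 and boronic acid 3 (ring D–O–C4 bond by oxidative copper coupling), and 22 to 21 by bromination beside the hydroxyl.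

**20 from 14 and 15 (key disconnection).** Ring B is taken apart completely. The bonds C7–C7a, C6–C7, C5a–C12c and C12b–C12c are cut. This leaves the benzofuran C7a=C12b bond, a two-carbon ketene unit (C12c and C7, the carbonyl and diazo carbons of 14) and the two alkyne carbons of 15 (C5a and C6). The cut is made here, and not at the biaryl bond or at a furan C–O bond, because the benzannulation creates the whole substitution pattern of ring B and at the same time distinguishes its oxygens by origin:
- the oxygen on C12c is the ketene oxygen and appears as the only free hydroxyl;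
- the oxygens on C5a and C6 arrive as tert-butyl ethers;
- the oxygen on C7a is the furan oxygen;
- C7 receives hydrogen.

The precursor 14 is a plain 2-acylbenzofuran; the product 20 is a dibenzofuran with a pentasubstituted ring B. The forward reaction has to generate an arylketene, add it across 15 and close a six-membered ring onto C3 of the benzofuran.

**14 from 12, and 12 from 8 and 9.** The diazo group is put on the methyl ketone 12 by diazo transfer. The furan ring of 12 is cut at O8–C(furan) and at the furan C=C bond, which leads to salicylaldehyde 8 and chloroketone 9 (Rap–Stoermer condensation).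

**8 from 6.** The formyl carbon, which becomes C12b, is removed from the only free position ortho to the hydroxyl of 6.

**6 from 4, 4 from 2 and 3, 2 from 1.** The hydroxyl of 6, the future O8, is traced to the formyl group of 4 (Dakin oxidation). In 2 this formyl group is the neighbour of the hydroxyl that receives ring E. After oxidation the new phenol oxygen therefore sits beside C9–O–ring E, which is the relationship the target needs between O8 and the C9 aryloxy group. 4 is cut at the ring E–O bond into 2 and 3, and the methoxy group para to the hydroxyl of 2 is traced to the bromide of 1.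

## Alternatives that were turned down

**Alternative 1:** the textbook route: cross-coupling for the furan, copper for the dioxin.
- Disconnection: C12a–C12b by palladium-catalysed intramolecular C–H arylation of the bromo diaryl ether A1 to the dibenzofuran A2. The dioxin then comes from a twofold copper-mediated etherification of a ring B 1,2-diol with a ring A ortho-dibromide, and rings D and E from further Ullmann couplings.
- Reason against: in A2 the three neighbouring methoxy groups on C12c, C5a and C6 are chemically alike. Freeing exactly the first two would need a ring B building block with four different oxygen substituents and a bromine, which is itself a long synthesis.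
- The ring B diol would then meet an unsymmetrical, electron-rich dibromide in two orientations with no electronic bias between them.
- Each intermolecular copper coupling would join a di-ortho-substituted phenol to a di-ortho-substituted, deactivated aryl halide. The route is longer and carries its risk in three places instead of one.

**Alternative 2:** biomimetic oxidative phenol coupling.
- Disconnection: C12a–C12b by oxidative cross-coupling of eckol A3 with triol A4 to the biaryl A5, then O8–C8a by acid-catalysed loss of water.
- Reason against: A3 and A4 together offer nine nucleophilic CH positions and eleven hydroxyls. One-electron oxidation gives C–C and C–O bonds, homo- and cross-coupling, with nothing in the substrates to direct it.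
- Dehydration of A5 can use either of the two ring C hydroxyls ortho to the biaryl bond; only the one beside the C9 aryloxy group leads to 29.
- The free polyphenols are over-oxidised to quinones, and A3 still has to be made with the whole dioxin problem unsolved.

**Alternative 3:** quinone–phenol annulation for the dibenzofuran.
- Disconnection: C12a–C12b and C7a–O8 in one operation, by acid-mediated arylation of quinone A6 with phenol 6 and cyclodehydration to dibenzofuranol A7.
- Reason against: the CH carbons of A6 are the α-carbons of two vinylogous esters and are not electrophilic. The nucleophilic carbon of 6 would attack the methoxy-bearing carbons by addition–elimination and give the wrong connectivity.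
- Even if A7 formed, its free hydroxyl would sit on C5a, with methyl ethers on both C12c and C6. The oxygen that must make the first bond to ring A would not be singled out, and the orientation problem of the dioxin would return together with a selective demethylation.

Key step: step 7

## Route

Step 1
Reactants: 1 5-bromo-2-hydroxy-3-methoxybenzaldehyde
Product: 2 2-hydroxy-3,5-dimethoxybenzaldehyde
Conditions: NaOMe (5 equiv), CuCl (10 mol %), DMF/MeOH, 110 °C; aq. HCl work-up
Reagents that add atoms: sodium methoxide, [Na+].[O-]C
Why: Copper-catalysed methoxylation of an aryl bromide (Ullmann-type ether synthesis), as used to turn bromovanillins into syringaldehyde-type ethers; the phenoxide formed under the conditions shields the aldehyde from methoxide.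

Step 2
Reactants: 2 2-hydroxy-3,5-dimethoxybenzaldehyde; 3 (3,5-dimethoxyphenyl)boronic acid
Product: 4 2-(3,5-dimethoxyphenoxy)-3,5-dimethoxybenzaldehyde
Conditions: 3 (2 equiv), Cu(OAc)2 (20 mol %), pyridine, 4 Å MS, CH2Cl2, O2 (1 atm), rt
Reagents that add atoms: none
Why: Chan–Lam coupling at the only hydroxyl; it runs at room temperature, tolerates the aldehyde and places ring E on the oxygen that will be the neighbour of the future furan oxygen.

Step 3
Reactants: 4 2-(3,5-dimethoxyphenoxy)-3,5-dimethoxybenzaldehyde
Product: 6 2-(3,5-dimethoxyphenoxy)-3,5-dimethoxyphenol, via aryl formate 5 (not isolated)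
Conditions: mCPBA, CH2Cl2, 0 °C to rt; aq. NaHCO3 wash; then K2CO3 (cat.), MeOH, rt
Reagents that add atoms: 3-chloroperoxybenzoic acid (mCPBA), OOC(=O)c1cccc(Cl)c1
Why: Dakin-type Baeyer–Villiger oxidation; the aryl group, made electron-rich by the ortho aryloxy oxygen, should migrate in preference to hydrogen, and methanolysis of formate 5 should free the phenol beside the aryloxy carbon.

Step 4
Reactants: 6 2-(3,5-dimethoxyphenoxy)-3,5-dimethoxyphenol
Product: 8 3-(3,5-dimethoxyphenoxy)-2-hydroxy-4,6-dimethoxybenzaldehyde, via hydroxymethylphenol 7 (not isolated)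
Conditions: MgCl2, Et3N, (CH2O)n, MeCN, reflux; aq. HCl work-up
Reagents that add atoms: formaldehyde (as paraformaldehyde), C=O
Why: Magnesium-mediated ortho-formylation (Casnati–Skattebøl); the magnesium phenoxide delivers formaldehyde only to the single free ortho position, so ring E and the other CH of ring C are not touched, and a second equivalent of formaldehyde should oxidise 7 by hydride transfer.

Step 5
Reactants: 8 3-(3,5-dimethoxyphenoxy)-2-hydroxy-4,6-dimethoxybenzaldehyde; 9 chloroacetone
Product: 12 1-[7-(3,5-dimethoxyphenoxy)-4,6-dimethoxy-1-benzofuran-2-yl]ethan-1-one, via aryloxyacetone 10 (not isolated), via aldol adduct 11 (not isolated)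
Conditions: K2CO3, DMF, 80 °C
Reagents that add atoms: none
Why: Rap–Stoermer condensation: O-alkylation of the phenoxide, intramolecular aldol addition to the neighbouring aldehyde and dehydration, driven by formation of the aromatic furan; the phenol oxygen becomes O8 and the formyl carbon becomes C12b.

Step 6
Reactants: 12 1-[7-(3,5-dimethoxyphenoxy)-4,6-dimethoxy-1-benzofuran-2-yl]ethan-1-one
Product: 14 2-diazo-1-[7-(3,5-dimethoxyphenoxy)-4,6-dimethoxy-1-benzofuran-2-yl]ethan-1-one, via trifluoroacetyl diketone 13 (not isolated)
Conditions: LiN(SiMe3)2, THF, −78 °C; CF3CO2CH2CF3; aq. HCl work-up; then MsN3, Et3N, H2O, MeCN, rt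
Reagents that add atoms: methanesulfonyl azide, CS(=O)(=O)N=[N+]=[N-]; 2,2,2-trifluoroethyl trifluoroacetate, O=C(OCC(F)(F)F)C(F)(F)F (its trifluoroacetyl group stays only in 13)
Why: Detrifluoroacetylative diazo transfer (Regitz type): Claisen condensation activates the methyl ketone as a 1,3-diketone, and diazo transfer with loss of the trifluoroacetyl group should give the diazomethyl ketone, a standard sequence for aryl methyl ketones.

Step 7
Reactants: 14 2-diazo-1-[7-(3,5-dimethoxyphenoxy)-4,6-dimethoxy-1-benzofuran-2-yl]ethan-1-one; 15 di-tert-butoxyethyne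
Product: 20 2,3-di-tert-butoxy-6-(3,5-dimethoxyphenoxy)-7,9-dimethoxydibenzo[b,d]furan-1-ol, via arylketene 16 (not isolated), via cyclobutenone 17 (not isolated), via dienylketene 18 (not isolated), via dienone 19 (not isolated)
Conditions: hν (medium-pressure Hg lamp, Pyrex filter), 15 (3 equiv), ClCH2CH2Cl, 20 °C; evaporation of excess 15; then toluene, 80 °C
Reagents that add atoms: none
Why: Danheiser benzannulation in its diazo ketone (photo-Wolff) form. Irradiation of 14 expels nitrogen and the benzofuran-2-yl group shifts to the carbene carbon (Wolff rearrangement, new C7–C7a bond) to give arylketene 16, which should add to the electron-rich alkyne 15 in a [2+2] cycloaddition (new C12c–C5a and C7–C6 bonds) to give cyclobutenone 17. A four-electron conrotatory ring opening of 17 breaks the old C12c–C7 bond and gives dienylketene 18, and a six-electron disrotatory electrocyclisation of 18, in which the furan C7a=C12b bond is the third π bond, closes ring B at C12b–C12c; tautomerisation of dienone 19 makes ring B aromatic. The closest known reactions are the benzannulations of aryl and heteroaryl diazomethyl ketones with alkoxy- and silyloxyalkynes and the [2+2] additions of ketenes to 15. No stereocentre remains in 20, because those of 17 and 19 are lost on ring opening and on tautomerisation. The step needs regiocontrol in the cycloaddition and in the ring closure: the first question is removed by the twofold symmetry of 15, the second by the fact that the ketene carbon can reach only C3 of the benzofuran, and the ring opening of 17 is reversible so that the isomer of 18 with the benzofuran cis to the ketene is drained through the irreversible closure. Excess 15 and 20 °C in the photochemical stage are needed because 15 loses isobutene when heated and because the phenol product can add to free ketene.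

Step 8
Reactants: 21 2-fluoro-4-hydroxy-5-methoxybenzaldehyde
Product: 22 3-bromo-2-fluoro-4-hydroxy-5-methoxybenzaldehyde
Conditions: Br2, AcOH, rt
Reagents that add atoms: bromine, BrBr
Why: Electrophilic aromatic bromination directed by the hydroxyl, whose only free ortho position is C3 (the para position carries the formyl group), as in the bromination of vanillin.

Step 9
Reactants: 22 3-bromo-2-fluoro-4-hydroxy-5-methoxybenzaldehyde; 3 (3,5-dimethoxyphenyl)boronic acid
Product: 23 3-bromo-4-(3,5-dimethoxyphenoxy)-2-fluoro-5-methoxybenzaldehyde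
Conditions: 3 (2.5 equiv), Cu(OAc)2 (20 mol %), pyridine, Et3N, 4 Å MS, CH2Cl2, O2 (1 atm), rt
Reagents that add atoms: none
Why: Chan–Lam coupling of a phenol flanked by bromine and methoxy; the aryl bromide and fluoride do not react with the copper catalyst at room temperature, and ring D is attached before ring A meets ring B.

Step 10
Reactants: 20 2,3-di-tert-butoxy-6-(3,5-dimethoxyphenoxy)-7,9-dimethoxydibenzo[b,d]furan-1-ol; 23 3-bromo-4-(3,5-dimethoxyphenoxy)-2-fluoro-5-methoxybenzaldehyde
Product: 24 3-bromo-2-{[2,3-di-tert-butoxy-6-(3,5-dimethoxyphenoxy)-7,9-dimethoxydibenzo[b,d]furan-1-yl]oxy}-4-(3,5-dimethoxyphenoxy)-5-methoxybenzaldehyde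
Conditions: Cs2CO3, DMSO, 90 °C, Ar
Reagents that add atoms: none
Why: SNAr at a fluoride ortho to the formyl group, which stabilises the Meisenheimer intermediate, helped inductively by the neighbouring bromine; 20 has a single free hydroxyl, so the O13–C13a ether should form in one orientation only.

Step 11
Reactants: 24 3-bromo-2-{[2,3-di-tert-butoxy-6-(3,5-dimethoxyphenoxy)-7,9-dimethoxydibenzo[b,d]furan-1-yl]oxy}-4-(3,5-dimethoxyphenoxy)-5-methoxybenzaldehyde
Product: 26 3-bromo-2-{[2,3-di-tert-butoxy-6-(3,5-dimethoxyphenoxy)-7,9-dimethoxydibenzo[b,d]furan-1-yl]oxy}-4-(3,5-dimethoxyphenoxy)-5-methoxyphenol, via aryl formate 25 (not isolated)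
Conditions: mCPBA, CH2Cl2, 0 °C to rt; aq. NaHCO3 wash; then K2CO3 (cat.), MeOH, 0 °C
Reagents that add atoms: 3-chloroperoxybenzoic acid (mCPBA), OOC(=O)c1cccc(Cl)c1
Why: Dakin-type Baeyer–Villiger oxidation; the formyl group has aryloxy oxygens ortho and para, so aryl migration should prevail, and at this stage the molecule carries no free phenol that the peracid could oxidise.

Step 12
Reactants: 26 3-bromo-2-{[2,3-di-tert-butoxy-6-(3,5-dimethoxyphenoxy)-7,9-dimethoxydibenzo[b,d]furan-1-yl]oxy}-4-(3,5-dimethoxyphenoxy)-5-methoxyphenol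
Product: 27 1-[2-bromo-3-(3,5-dimethoxyphenoxy)-6-hydroxy-4-methoxyphenoxy]-6-(3,5-dimethoxyphenoxy)-7,9-dimethoxydibenzo[b,d]furan-2,3-diol
Conditions: CF3CO2H, Et3SiH, CH2Cl2, 0 °C, Ar
Reagents that add atoms: none
Why: Acidolysis of the two aryl tert-butyl ethers through the tert-butyl cation, which triethylsilane reduces before it can alkylate the electron-rich rings (Friedel–Crafts); methyl ethers, diaryl ethers and the aryl bromide are stable to these conditions.

Step 13
Reactants: 27 1-[2-bromo-3-(3,5-dimethoxyphenoxy)-6-hydroxy-4-methoxyphenoxy]-6-(3,5-dimethoxyphenoxy)-7,9-dimethoxydibenzo[b,d]furan-2,3-diol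
Product: 28 4,9-bis(3,5-dimethoxyphenoxy)-3,10,12-trimethoxy[1]benzofuro[3,2-a]oxanthrene-1,6-diol
Conditions: CuI (20 mol %), N,N-dimethylglycine (40 mol %), Cs2CO3, 1,4-dioxane (degassed), 100 °C, Ar
Reagents that add atoms: none
Why: Intramolecular Ullmann diaryl ether synthesis, the classical closure of dibenzodioxins from 2-(2-bromophenoxy)phenols; only the oxygen on C5a can reach C4a in a six-membered ring, the oxygen on C6 would need a seven-membered ring.

Step 14
Reactants: 28 4,9-bis(3,5-dimethoxyphenoxy)-3,10,12-trimethoxy[1]benzofuro[3,2-a]oxanthrene-1,6-diol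
Product: 29 phlorofucofuroeckol A, 4,9-bis(3,5-dihydroxyphenoxy)[1]benzofuro[3,2-a]oxanthrene-1,3,6,10,12-pentol
Conditions: BBr3 (20 equiv), CH2Cl2, −78 °C to rt; MeOH, then H2O; work-up under Ar
Reagents that add atoms: none
Why: Lewis-acid cleavage of the seven aryl methyl ethers by bromide attack on the methyl group of the boron-complexed ether; the diaryl ether, furan and dioxin C–O bonds join two sp2 carbons and should not be cleaved.

## Compound list

1 | 5-bromo-2-hydroxy-3-methoxybenzaldehyde | COc1cc(Br)cc(C=O)c1O | starting material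
2 | 2-hydroxy-3,5-dimethoxybenzaldehyde | COc1cc(OC)c(O)c(C=O)c1 | intermediate
3 | (3,5-dimethoxyphenyl)boronic acid | COc1cc(OC)cc(B(O)O)c1 | starting material
4 | 2-(3,5-dimethoxyphenoxy)-3,5-dimethoxybenzaldehyde | COc1cc(OC)c(Oc2cc(OC)cc(OC)c2)c(C=O)c1 | intermediate
5 | 2-(3,5-dimethoxyphenoxy)-3,5-dimethoxyphenyl formate (formed in the flask) | COc1cc(OC)c(Oc2cc(OC)cc(OC)c2)c(OC=O)c1 | intermediate
6 | 2-(3,5-dimethoxyphenoxy)-3,5-dimethoxyphenol | COc1cc(O)c(Oc2cc(OC)cc(OC)c2)c(OC)c1 | intermediate
7 | 2-(3,5-dimethoxyphenoxy)-6-(hydroxymethyl)-3,5-dimethoxyphenol (formed in the flask as its magnesium phenoxide) | COc1cc(OC)c(Oc2cc(OC)cc(OC)c2)c(O)c1CO | intermediate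
8 | 3-(3,5-dimethoxyphenoxy)-2-hydroxy-4,6-dimethoxybenzaldehyde | COc1cc(OC)c(Oc2cc(OC)cc(OC)c2)c(O)c1C=O | intermediate
9 | chloroacetone (1-chloropropan-2-one) | CC(=O)CCl | starting material
10 | 1-[2-(3,5-dimethoxyphenoxy)-6-formyl-3,5-dimethoxyphenoxy]propan-2-one (formed in the flask) | COc1cc(OC)c(Oc2cc(OC)cc(OC)c2)c(OCC(C)=O)c1C=O | intermediate
11 | 1-[7-(3,5-dimethoxyphenoxy)-3-hydroxy-4,6-dimethoxy-2,3-dihydro-1-benzofuran-2-yl]ethan-1-one (formed in the flask, racemic mixture of diastereomers) | COc1cc(OC)c(Oc2cc(OC)cc(OC)c2)c2OC(C(C)=O)C(O)c12 | intermediate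
12 | 1-[7-(3,5-dimethoxyphenoxy)-4,6-dimethoxy-1-benzofuran-2-yl]ethan-1-one | COc1cc(OC)c(Oc2cc(OC)cc(OC)c2)c2oc(C(C)=O)cc12 | intermediate
13 | 1-[7-(3,5-dimethoxyphenoxy)-4,6-dimethoxy-1-benzofuran-2-yl]-4,4,4-trifluorobutane-1,3-dione (crude, not purified) | COc1cc(OC)c(Oc2cc(OC)cc(OC)c2)c2oc(C(=O)CC(=O)C(F)(F)F)cc12 | intermediate
14 | 2-diazo-1-[7-(3,5-dimethoxyphenoxy)-4,6-dimethoxy-1-benzofuran-2-yl]ethan-1-one | COc1cc(OC)c(Oc2cc(OC)cc(OC)c2)c2oc(C(=O)C=[N+]=[N-])cc12 | intermediate
15 | di-tert-butoxyethyne | CC(C)(C)OC#COC(C)(C)C | starting material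
16 | 2-[7-(3,5-dimethoxyphenoxy)-4,6-dimethoxy-1-benzofuran-2-yl]ethen-1-one (arylketene, formed in the flask) | COc1cc(OC)c(Oc2cc(OC)cc(OC)c2)c2oc(C=C=O)cc12 | intermediate
17 | 2,3-di-tert-butoxy-4-[7-(3,5-dimethoxyphenoxy)-4,6-dimethoxy-1-benzofuran-2-yl]cyclobut-2-en-1-one (formed in the flask, racemic) | COc1cc(OC)c(Oc2cc(OC)cc(OC)c2)c2oc(C3C(=O)C(OC(C)(C)C)=C3OC(C)(C)C)cc12 | intermediate
18 | (3E)-2,3-di-tert-butoxy-4-[7-(3,5-dimethoxyphenoxy)-4,6-dimethoxy-1-benzofuran-2-yl]buta-1,3-dien-1-one (dienylketene, formed in the flask) | COc1cc(OC)c(Oc2cc(OC)cc(OC)c2)c2oc(\C=C(OC(C)(C)C)/C(OC(C)(C)C)=C=O)cc12 | intermediate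
19 | 2,3-di-tert-butoxy-6-(3,5-dimethoxyphenoxy)-7,9-dimethoxy-9bH-dibenzo[b,d]furan-1-one (keto tautomer of 20, formed in the flask, racemic) | COc1cc(OC)c(Oc2cc(OC)cc(OC)c2)c2OC3=CC(OC(C)(C)C)=C(OC(C)(C)C)C(=O)C3c12 | intermediate
20 | 2,3-di-tert-butoxy-6-(3,5-dimethoxyphenoxy)-7,9-dimethoxydibenzo[b,d]furan-1-ol | COc1cc(OC)c(Oc2cc(OC)cc(OC)c2)c2oc3cc(OC(C)(C)C)c(OC(C)(C)C)c(O)c3c12 | intermediate
21 | 2-fluoro-4-hydroxy-5-methoxybenzaldehyde | COc1cc(C=O)c(F)cc1O | starting material
22 | 3-bromo-2-fluoro-4-hydroxy-5-methoxybenzaldehyde | COc1cc(C=O)c(F)c(Br)c1O | intermediate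
23 | 3-bromo-4-(3,5-dimethoxyphenoxy)-2-fluoro-5-methoxybenzaldehyde | COc1cc(C=O)c(F)c(Br)c1Oc1cc(OC)cc(OC)c1 | intermediate
24 | 3-bromo-2-{[2,3-di-tert-butoxy-6-(3,5-dimethoxyphenoxy)-7,9-dimethoxydibenzo[b,d]furan-1-yl]oxy}-4-(3,5-dimethoxyphenoxy)-5-methoxybenzaldehyde | COc1cc(C=O)c(Oc2c(OC(C)(C)C)c(OC(C)(C)C)cc3oc4c(Oc5cc(OC)cc(OC)c5)c(OC)cc(OC)c4c23)c(Br)c1Oc1cc(OC)cc(OC)c1 | intermediate
25 | 3-bromo-2-{[2,3-di-tert-butoxy-6-(3,5-dimethoxyphenoxy)-7,9-dimethoxydibenzo[b,d]furan-1-yl]oxy}-4-(3,5-dimethoxyphenoxy)-5-methoxyphenyl formate (formed in the flask) | COc1cc(OC=O)c(Oc2c(OC(C)(C)C)c(OC(C)(C)C)cc3oc4c(Oc5cc(OC)cc(OC)c5)c(OC)cc(OC)c4c23)c(Br)c1Oc1cc(OC)cc(OC)c1 | intermediate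
26 | 3-bromo-2-{[2,3-di-tert-butoxy-6-(3,5-dimethoxyphenoxy)-7,9-dimethoxydibenzo[b,d]furan-1-yl]oxy}-4-(3,5-dimethoxyphenoxy)-5-methoxyphenol | COc1cc(O)c(Oc2c(OC(C)(C)C)c(OC(C)(C)C)cc3oc4c(Oc5cc(OC)cc(OC)c5)c(OC)cc(OC)c4c23)c(Br)c1Oc1cc(OC)cc(OC)c1 | intermediate
27 | 1-[2-bromo-3-(3,5-dimethoxyphenoxy)-6-hydroxy-4-methoxyphenoxy]-6-(3,5-dimethoxyphenoxy)-7,9-dimethoxydibenzo[b,d]furan-2,3-diol | COc1cc(O)c(Oc2c(O)c(O)cc3oc4c(Oc5cc(OC)cc(OC)c5)c(OC)cc(OC)c4c23)c(Br)c1Oc1cc(OC)cc(OC)c1 | intermediate
28 | 4,9-bis(3,5-dimethoxyphenoxy)-3,10,12-trimethoxy[1]benzofuro[3,2-a]oxanthrene-1,6-diol | COc1cc(OC)cc(Oc2c(OC)cc(O)c3c2Oc2c(O)cc4oc5c(Oc6cc(OC)cc(OC)c6)c(OC)cc(OC)c5c4c2O3)c1 | intermediate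
29 | phlorofucofuroeckol A, 4,9-bis(3,5-dihydroxyphenoxy)[1]benzofuro[3,2-a]oxanthrene-1,3,6,10,12-pentol | Oc1cc(O)cc(Oc2c(O)cc(O)c3c2Oc2c(O)cc4oc5c(Oc6cc(O)cc(O)c6)c(O)cc(O)c5c4c2O3)c1 | target

## Step count and risk

Total: 14 steps. Longest linear sequence: 12 steps (steps 1 to 7 and 10 to 14); steps 8 and 9 form a two-step branch.

**Step 7 (key step).**
- What may go wrong: the arylketene is consumed by dimerisation or by addition of the phenol product instead of by the alkyne; 15 loses isobutene before the cycloaddition; light absorption by the products causes photodegradation; or the cascade stalls at 17 because the closure onto C3 of the benzofuran takes place beside the peri methoxy group of ring C.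
- Fallback, from 14 back to 20, without light and with the ketene made by elimination:
  - a Wolff rearrangement of 14 catalysed by silver benzoate AgO2CPh (Et3N, aqueous 1,4-dioxane) should give 2-[7-(3,5-dimethoxyphenoxy)-4,6-dimethoxy-1-benzofuran-2-yl]acetic acid F1;
  - oxalyl chloride should turn it into the acid chloride F2;
  - slow addition of Et3N to F2 and 15 in CH2Cl2 at 0 to 20 °C should give ketene 16 by dehydrochlorination and from it cyclobutenone 17, which is then heated in toluene at 80 °C to reach 20 by the same electrocyclic sequence.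

**Step 10.**
- What may go wrong: slow substitution, because a phenoxide flanked by a tert-butoxy group and the peri methoxy group attacks a fluoride flanked by formyl and bromine; this leaves time for exchange of the ring D aryloxy group para to the formyl group and for air oxidation of the phenoxide.
- Fallback, from 20 back to 24, with a metal-catalysed C–O coupling in place of SNAr:
  - purchasable 2-bromo-4-hydroxy-5-methoxybenzaldehyde F3 is brominated ortho to the hydroxyl (Br2, AcOH) to 2,3-dibromo-4-hydroxy-5-methoxybenzaldehyde F4;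
  - Chan–Lam coupling with 3 gives 2,3-dibromo-4-(3,5-dimethoxyphenoxy)-5-methoxybenzaldehyde F5;
  - coupling of 20 with F5 (Pd(OAc)2, 2-di-tert-butylphosphino-2′,4′,6′-triisopropylbiphenyl, K3PO4, toluene, 100 °C), in which oxidative addition should prefer the C–Br bond ortho to the formyl group, gives 24.

**Step 13.**
- What may go wrong: binding of the copper catalyst by the neighbouring hydroxyls on C5a and C6, oxidation of the electron-rich triphenolate, and protodebromination in place of ring closure.
- Fallback, from 24 back to 28, closing the dioxin before the Dakin oxidation so that the bromide sits on an electron-poorer ring A without a phenoxide: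
  - acidolysis of 24 (CF3CO2H, Et3SiH) gives the diol aldehyde F6;
  - the copper-catalysed closure of F6 gives the pentacyclic aldehyde F7;
  - mCPBA turns F7 into the pentacyclic formate F8, and methanolysis of F8 gives 28.

**Step 2 (the same applies to step 9).**
- What may go wrong: slow transmetalation and coupling of a hydrogen-bonded, ortho-disubstituted (in step 9 also acidic) phenol, so that protodeboronation and homocoupling of 3 take over.
- Fallback, from 2 back to 4 (and likewise from 22 to 23), metal-free arylation with a diaryliodonium salt: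
  - 1-iodo-3,5-dimethoxybenzene F9 is oxidised with mCPBA and TsOH·H2O to the hydroxy(tosyloxy)iodoarene F10;
  - F10 is trapped in the same flask by 1,3,5-trimethoxybenzene as (3,5-dimethoxyphenyl)(2,4,6-trimethoxyphenyl)iodonium tosylate F11;
  - the phenoxide of 2 (K2CO3, MeCN, 40 °C) is arylated by F11 through ligand coupling on iodine, the trimethoxyphenyl group staying on iodine, to give 4.

**Step 14.**
- What may go wrong: incomplete cleavage of seven methyl ethers as boron aryloxides precipitate, acid-induced ether exchange on the trioxygenated rings, and loss of the free nonaphenol by air oxidation during isolation.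
- Fallback, from 28 back to 29, isolation through a stable derivative:
  - the crude product of the BBr3 reaction is acetylated in the same flask (Ac2O, pyridine, 4-dimethylaminopyridine) to the nonaacetate F12, which should be stable to air and silica gel;
  - partially methylated acetates are separated at this stage and returned to the demethylation;
  - F12 is deacetylated with methanolic HCl (from acetyl chloride and MeOH) under argon to 29.

## Further compounds

F1 | step 7 | 2-[7-(3,5-dimethoxyphenoxy)-4,6-dimethoxy-1-benzofuran-2-yl]acetic acid | COc1cc(OC)c(Oc2cc(OC)cc(OC)c2)c2oc(CC(=O)O)cc12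
F2 | step 7 | 2-[7-(3,5-dimethoxyphenoxy)-4,6-dimethoxy-1-benzofuran-2-yl]acetyl chloride | COc1cc(OC)c(Oc2cc(OC)cc(OC)c2)c2oc(CC(=O)Cl)cc12
F3 | step 10 | 2-bromo-4-hydroxy-5-methoxybenzaldehyde | COc1cc(C=O)c(Br)cc1O
F4 | step 10 | 2,3-dibromo-4-hydroxy-5-methoxybenzaldehyde | COc1cc(C=O)c(Br)c(Br)c1O
F5 | step 10 | 2,3-dibromo-4-(3,5-dimethoxyphenoxy)-5-methoxybenzaldehyde | COc1cc(C=O)c(Br)c(Br)c1Oc1cc(OC)cc(OC)c1
F6 | step 13 | 3-bromo-2-{[6-(3,5-dimethoxyphenoxy)-2,3-dihydroxy-7,9-dimethoxydibenzo[b,d]furan-1-yl]oxy}-4-(3,5-dimethoxyphenoxy)-5-methoxybenzaldehyde | COc1cc(C=O)c(Oc2c(O)c(O)cc3oc4c(Oc5cc(OC)cc(OC)c5)c(OC)cc(OC)c4c23)c(Br)c1Oc1cc(OC)cc(OC)c1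
F7 | step 13 | 4,9-bis(3,5-dimethoxyphenoxy)-6-hydroxy-3,10,12-trimethoxy[1]benzofuro[3,2-a]oxanthrene-1-carbaldehyde | COc1cc(OC)cc(Oc2c(OC)cc(C=O)c3c2Oc2c(O)cc4oc5c(Oc6cc(OC)cc(OC)c6)c(OC)cc(OC)c5c4c2O3)c1
F8 | step 13 | 4,9-bis(3,5-dimethoxyphenoxy)-6-hydroxy-3,10,12-trimethoxy[1]benzofuro[3,2-a]oxanthren-1-yl formate | COc1cc(OC)cc(Oc2c(OC)cc(OC=O)c3c2Oc2c(O)cc4oc5c(Oc6cc(OC)cc(OC)c6)c(OC)cc(OC)c5c4c2O3)c1
F9 | step 2 | 1-iodo-3,5-dimethoxybenzene | COc1cc(I)cc(OC)c1
F10 | step 2 | 1-[hydroxy(tosyloxy)iodo]-3,5-dimethoxybenzene | COc1cc(OC)cc(I(O)OS(=O)(=O)c2ccc(C)cc2)c1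
F11 | step 2 | (3,5-dimethoxyphenyl)(2,4,6-trimethoxyphenyl)iodonium 4-methylbenzenesulfonate | COc1cc(OC)cc([I+]c2c(OC)cc(OC)cc2OC)c1.Cc1ccc(S(=O)(=O)[O-])cc1
F12 | step 14 | phlorofucofuroeckol A nonaacetate | CC(=O)Oc1cc(OC(C)=O)cc(Oc2c(OC(C)=O)cc(OC(C)=O)c3c2Oc2c(OC(C)=O)cc4oc5c(Oc6cc(OC(C)=O)cc(OC(C)=O)c6)c(OC(C)=O)cc(OC(C)=O)c5c4c2O3)c1
A1 | alternative 1 | 2-bromo-1-[2-(3,5-dimethoxyphenoxy)-3,5-dimethoxyphenoxy]-3,4,5-trimethoxybenzene | COc1cc(Oc2cc(OC)cc(OC)c2Oc2cc(OC)cc(OC)c2)c(Br)c(OC)c1OC
A2 | alternative 1 | 6-(3,5-dimethoxyphenoxy)-1,2,3,7,9-pentamethoxydibenzo[b,d]furan | COc1cc2oc3c(Oc4cc(OC)cc(OC)c4)c(OC)cc(OC)c3c2c(OC)c1OC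
A3 | alternative 2 | eckol, 4-(3,5-dihydroxyphenoxy)dibenzo[b,e][1,4]dioxine-1,3,6,8-tetrol | Oc1cc(O)cc(Oc2c(O)cc(O)c3c2Oc2c(O)cc(O)cc2O3)c1
A4 | alternative 2 | 2-(3,5-dihydroxyphenoxy)benzene-1,3,5-triol | Oc1cc(O)cc(Oc2c(O)cc(O)cc2O)c1
A5 | alternative 2 | 4-(3,5-dihydroxyphenoxy)-9-[3-(3,5-dihydroxyphenoxy)-2,4,6-trihydroxyphenyl]dibenzo[b,e][1,4]dioxine-1,3,6,8-tetrol | Oc1cc(O)cc(Oc2c(O)cc(O)c3c2Oc2c(O)cc(O)c(-c4c(O)cc(O)c(Oc5cc(O)cc(O)c5)c4O)c2O3)c1
A6 | alternative 3 | 2,6-dimethoxy-1,4-benzoquinone | COC1=CC(=O)C=C(OC)C1=O
A7 | alternative 3 | 6-(3,5-dimethoxyphenoxy)-1,3,7,9-tetramethoxydibenzo[b,d]furan-2-ol | COc1cc2oc3c(Oc4cc(OC)cc(OC)c4)c(OC)cc(OC)c3c2c(OC)c1O
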